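**Retrosynthetic overview**

1. The target comes from its ring-A trimethyl ether by a final chelation-controlled loss of one ortho methyl group (BCl3 held by the ketone); the two ortho methoxy groups of ring A are equivalent.
2. Ring C (the pyran) is cut at O1–C2. This allylic tertiary ether is the feature the plan rests on: C4, C3, C2 and the two methyls on C2 are a prenyl group on C4a, with the C8a oxygen ortho to it, so ring C is the 2-prenylresorcinol of ring B less two hydrogens. DDQ kept oxidised at an anode takes the hydride, and the vinyl ortho-quinone methide closes by oxa-6π electrocyclisation.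
3. The diaryl ketone is cut between the carbonyl carbon and ring A: 2,4,6-trimethoxyphenyllithium adds to a 2-prenyl-3,5-bis(methoxymethoxy)benzaldehyde and the carbinol is oxidised. An aldehyde accepts this hindered aryllithium far more readily than an amide or ester.
4. The aldehyde comes from 3,5-dihydroxybenzaldehyde by MOM protection, bromination at C2 and Stille prenylation. The acetals are orthogonal to the methyl ethers of ring A and, unlike silyl ethers, cannot shift from oxygen to carbon next to an aryl–metal bond.
5. Rings A and B are bought as benzenes; ring C is the only ring formed, in step 7.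

Key step: step 7

Remark: ring A is the trioxygenated benzoyl ring, ring B the benzo ring of the chromene, ring C the pyran; the target has no stereocentre, and the carbinol of step 4 is carried as a racemate.

**Step 1**
Reactants: 1 3,5-dihydroxybenzaldehyde
Product: 2 3,5-bis(methoxymethoxy)benzaldehyde
Conditions: MOMCl (2.5 equiv), i-Pr2NEt, CH2Cl2, 0 °C → rt
Reagents that add atoms: chloromethyl methyl ether, COCCl
Why: Base-mediated O-alkylation (Williamson-type) of both phenols with the reactive α-chloro ether should be clean beside the aldehyde, and the acetals survive bromination, palladium coupling, aryllithium and oxidation yet leave in mild acid that does not touch aryl methyl ethers.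

**Step 2**
Reactants: 2 3,5-bis(methoxymethoxy)benzaldehyde
Product: 3 2-bromo-3,5-bis(methoxymethoxy)benzaldehyde
Conditions: NBS (1.0 equiv), MeCN, 0 °C → rt
Reagents that add atoms: N-bromosuccinimide, O=C1CCC(=O)N1Br
Why: Electrophilic aromatic bromination should go to C2, ortho to one acetal oxygen and para to the other, because C4 between the two OMOM groups is shielded, which is the regiochemistry established for 3,5-dialkoxybenzaldehydes.

**Step 3**
Reactants: 3 2-bromo-3,5-bis(methoxymethoxy)benzaldehyde; 4 tributyl(3-methylbut-2-en-1-yl)stannane
Product: 5 3,5-bis(methoxymethoxy)-2-(3-methylbut-2-en-1-yl)benzaldehyde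
Conditions: Pd(PPh3)4 (5 mol %), DMF, 95 °C
Reagents that add atoms: none
Why: Stille cross-coupling, in which oxidative addition at the C–Br bond is helped by the ortho formyl group and reductive elimination at the less substituted allyl terminus should give the linear prenyl arene without touching the aldehyde or the acetals.

**Step 4**
Reactants: 5 3,5-bis(methoxymethoxy)-2-(3-methylbut-2-en-1-yl)benzaldehyde; 6 1,3,5-trimethoxybenzene
Product: 8 [3,5-bis(methoxymethoxy)-2-(3-methylbut-2-en-1-yl)phenyl](2,4,6-trimethoxyphenyl)methanol (racemic), via 2,4,6-trimethoxyphenyllithium 7 (not isolated)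
Conditions: 6, n-BuLi, THF, 0 °C → rt; then 5, −78 → 0 °C; H2O
Reagents that add atoms: none
Why: Directed ortho-lithiation of 1,3,5-trimethoxybenzene between two methoxy groups followed by 1,2-addition of the aryllithium to the aldehyde should give the diaryl carbinol, whose single stereocentre forms without control and is erased in step 5.

**Step 5**
Reactants: 8 [3,5-bis(methoxymethoxy)-2-(3-methylbut-2-en-1-yl)phenyl](2,4,6-trimethoxyphenyl)methanol (racemic)
Product: 9 [3,5-bis(methoxymethoxy)-2-(3-methylbut-2-en-1-yl)phenyl](2,4,6-trimethoxyphenyl)methanone
Conditions: IBX, DMSO, rt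
Reagents that add atoms: none
Why: IBX oxidation of a secondary benzylic alcohol runs under neutral conditions, which should avoid ionisation of the doubly activated carbinol and leave the trisubstituted alkene and the acetals alone.

**Step 6**
Reactants: 9 [3,5-bis(methoxymethoxy)-2-(3-methylbut-2-en-1-yl)phenyl](2,4,6-trimethoxyphenyl)methanone
Product: 10 [3,5-dihydroxy-2-(3-methylbut-2-en-1-yl)phenyl](2,4,6-trimethoxyphenyl)methanone
Conditions: HCl (1 M in MeOH), rt → 40 °C
Reagents that add atoms: none
Why: Acid-catalysed transacetalisation to methanol (MOM cleavage) should free both ring-B phenols, while aryl methyl ethers are inert and dilute acid near room temperature protonates the prenyl alkene too slowly to form the chroman.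

**Step 7**
Reactants: 10 [3,5-dihydroxy-2-(3-methylbut-2-en-1-yl)phenyl](2,4,6-trimethoxyphenyl)methanone
Product: 12 (7-hydroxy-2,2-dimethyl-2H-chromen-5-yl)(2,4,6-trimethoxyphenyl)methanone, via vinyl ortho-quinone methide 11 (not isolated)
Conditions: DDQ (20 mol %), LiClO4, MeCN/AcOH, graphite-felt anode, Pt cathode, divided cell, potential held at the DDQH2/DDQ wave, 40 °C
Reagents that add atoms: none
Why: DDQ, kept oxidised at the anode, removes hydride from the benzylic and allylic CH2 of ring B, whose cation is stabilised by the ortho and para hydroxyls, and loss of the C3–OH proton gives the vinyl ortho-quinone methide 11 while the cathode reduces the released protons to H2. The closest known reaction types are the stoichiometric DDQ dehydrogenative cyclisation of ortho-prenylphenols to 2,2-dimethyl-2H-chromenes and the anodic recycling of DDQ used to generate ortho-quinone methides from ortho-alkylated acylphenols. Ring C closes by a thermal disrotatory oxa-6π electrocyclisation of dienone 11, which makes the O1–C2 bond and leaves the C3–C4 alkene in place. No stereocentre is formed because C2 carries two methyl groups. The step needs hydride loss at the ring-B CH2 and no oxidation of ring A or of the product: the ring-B hydroxyls are meta to the carbonyl and feed the benzylic cation, the three methoxy donors of ring A are tied up in conjugation with the ketone, the potential stays at the mediator wave below direct arene oxidation, and the chromene has no benzylic C–H left. Ring size and position are fixed because the C3 hydroxyl is the only oxygen ortho to the prenyl group, the para C5 hydroxyl giving at most the para-quinone methide, which returns to 11 by proton transfer.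

**Step 8**
Reactants: 12 (7-hydroxy-2,2-dimethyl-2H-chromen-5-yl)(2,4,6-trimethoxyphenyl)methanone
Product: 13 (7-hydroxy-2,2-dimethyl-2H-chromen-5-yl)(2-hydroxy-4,6-dimethoxyphenyl)methanone
Conditions: BCl3 (1 M in CH2Cl2, 3 equiv), CH2Cl2, −78 → −20 °C; then cold H2O
Reagents that add atoms: none
Why: Chelation-controlled ortho-demethylation, in which BCl3 bridges the ketone oxygen and one flanking methoxy oxygen of ring A and chloride removes that methyl, after which the boron chelate should shield the second ortho methoxy group while the unchelated para methoxy group and the pyran ether stay intact at low temperature.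

**Compound list**

1 | 3,5-dihydroxybenzaldehyde | O=Cc1cc(O)cc(O)c1 | starting material
2 | 3,5-bis(methoxymethoxy)benzaldehyde | COCOc1cc(C=O)cc(OCOC)c1 | intermediate
3 | 2-bromo-3,5-bis(methoxymethoxy)benzaldehyde | COCOc1cc(C=O)c(Br)c(OCOC)c1 | intermediate
4 | tributyl(3-methylbut-2-en-1-yl)stannane | CCCC[Sn](CCCC)(CCCC)CC=C(C)C | starting material
5 | 3,5-bis(methoxymethoxy)-2-(3-methylbut-2-en-1-yl)benzaldehyde | COCOc1cc(C=O)c(CC=C(C)C)c(OCOC)c1 | intermediate
6 | 1,3,5-trimethoxybenzene | COc1cc(OC)cc(OC)c1 | starting material
7 | 2,4,6-trimethoxyphenyllithium | [Li]c1c(OC)cc(OC)cc1OC | intermediate (not isolated)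
8 | [3,5-bis(methoxymethoxy)-2-(3-methylbut-2-en-1-yl)phenyl](2,4,6-trimethoxyphenyl)methanol (racemic) | COCOc1cc(OCOC)c(CC=C(C)C)c(C(O)c2c(OC)cc(OC)cc2OC)c1 | intermediate
9 | [3,5-bis(methoxymethoxy)-2-(3-methylbut-2-en-1-yl)phenyl](2,4,6-trimethoxyphenyl)methanone | COCOc1cc(OCOC)c(CC=C(C)C)c(C(=O)c2c(OC)cc(OC)cc2OC)c1 | intermediate
10 | [3,5-dihydroxy-2-(3-methylbut-2-en-1-yl)phenyl](2,4,6-trimethoxyphenyl)methanone | COc1cc(OC)c(C(=O)c2cc(O)cc(O)c2CC=C(C)C)c(OC)c1 | intermediate
11 | (6Z)-3-hydroxy-6-(3-methylbut-2-en-1-ylidene)-5-(2,4,6-trimethoxybenzoyl)cyclohexa-2,4-dien-1-one | O=C1C=C(O)C=C(C(=O)c2c(OC)cc(OC)cc2OC)/C1=C/C=C(C)C | intermediate (not isolated)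
12 | (7-hydroxy-2,2-dimethyl-2H-chromen-5-yl)(2,4,6-trimethoxyphenyl)methanone | COc1cc(OC)c(C(=O)c2cc(O)cc3c2C=CC(C)(C)O3)c(OC)c1 | intermediate
13 | (7-hydroxy-2,2-dimethyl-2H-chromen-5-yl)(2-hydroxy-4,6-dimethoxyphenyl)methanone | COc1cc(O)c(C(=O)c2cc(O)cc3c2C=CC(C)(C)O3)c(OC)c1 | target

**Totals**

Total step count: 8. Longest linear sequence: 8 steps (1 → 13).

**Steps most likely to fail**

Step 7. The mediator may turn over too slowly at the electrode, so that the resorcinol is oxidised directly by one-electron pathways and oligomerises. The quinone methide may also be trapped by acetic acid or by a second phenol before it cyclises. The fallback sets out from 10 and comes back at 12, and replaces hydride abstraction by an ionic cyclisation and elimination. PhSeCl in CH2Cl2 at −78 °C should form the seleniranium ion of the prenyl alkene, which the ortho hydroxyl opens at the tertiary carbon (6-endo, Markovnikov) to give [7-hydroxy-2,2-dimethyl-3-(phenylselanyl)-3,4-dihydro-2H-chromen-5-yl](2,4,6-trimethoxyphenyl)methanone F1 (racemic at C3). Aqueous H2O2 in THF at 0 °C → rt then oxidises selenium, and syn-elimination, possible only towards the C4 hydrogens because C2 is quaternary, should give 12.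

Step 8. The Lewis acid may ionise the allylic tertiary O1–C2 ether, or the HCl released when BCl3 meets the free C7 phenol may add across the styrene-type C3–C4 alkene, leading to ring opening and oligomerisation; a second methyl ether may also be lost. The fallback sets out from 9 and comes back at 13, and moves the demethylation ahead of pyran formation so that the Lewis acid never meets ring C. Excess BCl3 in CH2Cl2 at −78 °C on the fully protected ketone 9, quenched inversely into cold aqueous NaHCO3, should cleave both MOM acetals and, through the ketone chelate, one ortho methyl ether, with no free hydroxyl present to release HCl beside the prenyl group before the quench. This gives [3,5-dihydroxy-2-(3-methylbut-2-en-1-yl)phenyl](2-hydroxy-4,6-dimethoxyphenyl)methanone F2, which is then cyclised under the conditions of step 7 to give 13 directly.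

Step 3. Oxidative addition at the doubly ortho-substituted bromide may be slow, the allyl unit may couple through its γ-carbon to give the 1,1-dimethylallyl isomer, or the double bond may migrate into conjugation. The fallback sets out from 3 and comes back at 5, and makes the aryl–prenyl bond by organocopper alkylation. HC(OMe)3 and catalytic PPTS in MeOH should convert 3 into 2-bromo-1-(dimethoxymethyl)-3,5-bis(methoxymethoxy)benzene F3. Bromine–lithium exchange (n-BuLi, THF, −78 °C), transmetalation with CuBr·SMe2 and alkylation with 1-bromo-3-methylbut-2-ene at its primary carbon should give 1-(dimethoxymethyl)-3,5-bis(methoxymethoxy)-2-(3-methylbut-2-en-1-yl)benzene F4. PPTS in wet acetone at rt then hydrolyses the dimethyl acetal, much faster than the aryl MOM ethers, to return 5.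

**Further compounds**

F1 | step 7 | [7-hydroxy-2,2-dimethyl-3-(phenylselanyl)-3,4-dihydro-2H-chromen-5-yl](2,4,6-trimethoxyphenyl)methanone (racemic) | COc1cc(OC)c(C(=O)c2cc(O)cc3c2CC([Se]c2ccccc2)C(C)(C)O3)c(OC)c1
F2 | step 8 | [3,5-dihydroxy-2-(3-methylbut-2-en-1-yl)phenyl](2-hydroxy-4,6-dimethoxyphenyl)methanone | COc1cc(O)c(C(=O)c2cc(O)cc(O)c2CC=C(C)C)c(OC)c1
F3 | step 3 | 2-bromo-1-(dimethoxymethyl)-3,5-bis(methoxymethoxy)benzene | COCOc1cc(OCOC)c(Br)c(C(OC)OC)c1
F4 | step 3 | 1-(dimethoxymethyl)-3,5-bis(methoxymethoxy)-2-(3-methylbut-2-en-1-yl)benzene | COCOc1cc(OCOC)c(CC=C(C)C)c(C(OC)OC)c1
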